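The oxolane ring is disconnected at C2–C3, the bond between the carbinol carbon and the ring carbon that carries O1 and the dienyl chain. The key step exploits the 3-oxybutanoyl pattern C3(O)–C4–C5(CH3)–O1 of this ring: C3 is generated as an acyl radical from the carboxyl carbon of (S)-3-hydroxybutanoate, whose hydroxyl oxygen (O1) bears an (E)-2-sulfonylvinyl group. One 5-exo-trig cyclisation closes the ring as the 2,5-cis 3-ketone with a sulfonylmethyl handle at C2; hydride reduction then gives the all-cis alcohol. The sulfone becomes an enal, and a Horner–Wadsworth–Emmons reaction with an isocoumarin-3-ylmethylphosphonate completes the (E,E)-diene.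

Key step: step 4

Remark: ring atoms are labelled as in the target oxolane (O1, C2 with the dienyl chain, C3 with the hydroxyl, C4, C5 with the methyl group), the diene carbons are C1′–C4′ counted from C2, isocoumarin positions follow 1H-isochromen-1-one numbering, and compounds 1, 2, 11, 13 and 16 are assumed to be purchased.

Step 1
Reactants: 1 tert-butyl (3S)-3-hydroxybutanoate; 2 ethynyl 4-methylphenyl sulfone
Product: 3 tert-butyl (3S)-3-{[(E)-2-(4-methylphenylsulfonyl)ethenyl]oxy}butanoate
Conditions: N-methylmorpholine (0.3 equiv), CH2Cl2, 0 °C to rt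
Reagents that add atoms: none
Why: Amine-catalysed oxa-Michael addition of the secondary alcohol to the ethynyl sulfone should give the (E)-2-alkoxyvinyl sulfone, a vinylogous sulfonate, while the C5 stereocentre bought with 1 is not touched.

Step 2
Reactants: 3 tert-butyl (3S)-3-{[(E)-2-(4-methylphenylsulfonyl)ethenyl]oxy}butanoate
Product: 4 (3S)-3-{[(E)-2-(4-methylphenylsulfonyl)ethenyl]oxy}butanoic acid
Conditions: CF3CO2H, CH2Cl2, 0 °C to rt
Reagents that add atoms: none
Why: Acidolysis of the tert-butyl ester by loss of 2-methylpropene frees the acid, and the electron-poor enol ether is stable to the acid.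

Step 3
Reactants: 4 (3S)-3-{[(E)-2-(4-methylphenylsulfonyl)ethenyl]oxy}butanoic acid
Product: 5 Se-phenyl (3S)-3-{[(E)-2-(4-methylphenylsulfonyl)ethenyl]oxy}butaneselenoate
Conditions: N-(phenylseleno)phthalimide, n-Bu3P, CH2Cl2, −30 °C to rt
Reagents that add atoms: N-(phenylseleno)phthalimide, O=C1c2ccccc2C(=O)N1[Se]c1ccccc1
Why: Selenoesterification through an acyloxyphosphonium ion and phenylselenolate gives the acyl radical precursor under neutral conditions that avoid β-elimination of the alkoxyvinyl sulfone.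

Step 4
Reactants: 5 Se-phenyl (3S)-3-{[(E)-2-(4-methylphenylsulfonyl)ethenyl]oxy}butaneselenoate
Product: 6 (2S,5S)-5-methyl-2-[(4-methylphenylsulfonyl)methyl]oxolan-3-one (2,5-cis)
Conditions: (Me3Si)3SiH, Et3B, air, benzene, rt
Reagents that add atoms: none
Why: Ethyl radicals from Et3B and oxygen start a chain in which the tris(trimethylsilyl)silyl radical abstracts the phenylseleno group to give the acyl radical at C3, which adds to the β-carbon C2 of the (E)-2-alkoxyvinyl sulfone, and the resulting α-sulfonyl radical takes hydrogen from the silane. The closest known reaction type is the acyl radical cyclisation of acyl selenides onto vinylogous carbonates and sulfonates that gives cis-2,5-disubstituted oxolan-3-ones. The oxolane ring closes in the 5-exo-trig mode through the new C2–C3 bond. The new stereocentre C2 is controlled by the C5 methyl group, which sits pseudo-equatorial in a chair-like transition state in which the vinyl sulfone is also pseudo-equatorial, so that the 2,5-cis ketone should result. The step needs cyclisation to outrun hydrogen transfer to the acyl radical and loss of CO, which is secured by the polarity match of the nucleophilic acyl radical with the electron-poor alkene, the slow hydrogen donor (Me3Si)3SiH, the primary alkyl nature of the acyl radical and the low temperature of the Et3B initiation. C3 is left at the ketone level so that its configuration can be set afterwards from the open face of the ring.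

Step 5
Reactants: 6 (2S,5S)-5-methyl-2-[(4-methylphenylsulfonyl)methyl]oxolan-3-one
Product: 7 (2S,3R,5S)-5-methyl-2-[(4-methylphenylsulfonyl)methyl]oxolan-3-ol (all-cis)
Conditions: LiBH(s-Bu)3, THF, −78 °C; then H2O
Reagents that add atoms: none
Why: In this substrate-controlled ketone reduction the bulky hydride attacks the face opposite the cis C2 and C5 substituents, which should set C3 as R and give the all-cis alcohol.

Step 6
Reactants: 7 (2S,3R,5S)-5-methyl-2-[(4-methylphenylsulfonyl)methyl]oxolan-3-ol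
Product: 8 tert-butyl(dimethyl){[(2S,3R,5S)-5-methyl-2-[(4-methylphenylsulfonyl)methyl]oxolan-3-yl]oxy}silane
Conditions: t-BuMe2SiOTf, 2,6-lutidine, CH2Cl2, 0 °C
Reagents that add atoms: tert-butyldimethylsilyl trifluoromethanesulfonate, CC(C)(C)[Si](C)(C)OS(=O)(=O)C(F)(F)F
Why: Silylation of the secondary alcohol with the silyl triflate and a hindered pyridine base masks O3 before the carbanion chemistry.

Step 7
Reactants: 8 tert-butyl(dimethyl){[(2S,3R,5S)-5-methyl-2-[(4-methylphenylsulfonyl)methyl]oxolan-3-yl]oxy}silane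
Product: 10 (2S,3R,5S)-3-(tert-butyldimethylsilyloxy)-5-methyloxolane-2-carbaldehyde, via α-silyloxy sulfone 9 (not isolated)
Conditions: n-BuLi, THF, −78 °C; Me3SiOOSiMe3, −78 to 0 °C
Reagents that add atoms: bis(trimethylsilyl) peroxide, C[Si](C)(C)OO[Si](C)(C)C
Why: In this oxidative desulfonylation the α-sulfonyl carbanion attacks the peroxide O–O bond and the α-silyloxy sulfone loses sulfinate on desilylation to give the aldehyde, with C2 and C3 untouched at low temperature.

Step 8
Reactants: 10 (2S,3R,5S)-3-(tert-butyldimethylsilyloxy)-5-methyloxolane-2-carbaldehyde; 11 (triphenylphosphoranylidene)acetaldehyde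
Product: 12 (2E)-3-[(2R,3R,5S)-3-(tert-butyldimethylsilyloxy)-5-methyloxolan-2-yl]prop-2-enal
Conditions: toluene, 80 °C
Reagents that add atoms: none
Why: Wittig olefination with the stabilised formyl ylide under neutral conditions should give the (E)-enal without epimerising the α-alkoxy aldehyde.

Step 9
Reactants: 13 methyl 2,4-dihydroxy-6-methylbenzoate
Product: 14 methyl 3-chloro-4,6-dihydroxy-2-methylbenzoate
Conditions: SO2Cl2, Et2O, 0 °C to rt
Reagents that add atoms: sulfuryl chloride, O=S(=O)(Cl)Cl
Why: Electrophilic aromatic chlorination should occur para to the hydrogen-bonded 2-hydroxyl and ortho to the 4-hydroxyl, at the ring carbon next to the methyl group, as in related orcinol carbonyl compounds.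

Step 10
Reactants: 14 methyl 3-chloro-4,6-dihydroxy-2-methylbenzoate
Product: 15 methyl 3-chloro-4,6-bis(methoxymethoxy)-2-methylbenzoate
Conditions: NaH, MeOCH2Cl, DMF, 0 °C to rt
Reagents that add atoms: chloromethyl methyl ether, COCCl
Why: Williamson-type O-alkylation of both phenoxides gives acetal ethers that tolerate the lithium amide of the next step.

Step 11
Reactants: 15 methyl 3-chloro-4,6-bis(methoxymethoxy)-2-methylbenzoate; 16 2-chloro-N-methoxy-N-methylacetamide
Product: 17 methyl 3-chloro-2-(3-chloro-2-oxopropyl)-4,6-bis(methoxymethoxy)benzoate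
Conditions: LiN(iPr)2, THF, −78 °C; then 16, −78 °C; then H2O
Reagents that add atoms: none
Why: Lateral lithiation of the ortho-toluate gives a benzylic anion whose acyl substitution on the N-methoxy-N-methylamide stops at the chelated tetrahedral adduct, so that the chloromethyl ketone is released only on work-up.

Step 12
Reactants: 17 methyl 3-chloro-2-(3-chloro-2-oxopropyl)-4,6-bis(methoxymethoxy)benzoate
Product: 18 5-chloro-3-(chloromethyl)-6,8-dihydroxy-1H-isochromen-1-one
Conditions: CF3CO2H, CH2Cl2, H2O, rt to 40 °C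
Reagents that add atoms: none
Why: Acid-catalysed enol lactonisation of the 2-(2-oxoalkyl)benzoate closes the isocoumarin ring, and the two acetal ethers are hydrolysed in the same operation.

Step 13
Reactants: 18 5-chloro-3-(chloromethyl)-6,8-dihydroxy-1H-isochromen-1-one
Product: 19 6,8-bis(tert-butyldimethylsilyloxy)-5-chloro-3-(chloromethyl)-1H-isochromen-1-one
Conditions: t-BuMe2SiOTf, 2,6-lutidine, CH2Cl2, 0 °C to rt
Reagents that add atoms: tert-butyldimethylsilyl trifluoromethanesulfonate, CC(C)(C)[Si](C)(C)OS(=O)(=O)C(F)(F)F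
Why: Silylation of both phenols, including the hydrogen-bonded 8-hydroxyl, with the silyl triflate gives fluoride-labile ethers and the hindered base leaves the allylic chloride alone.

Step 14
Reactants: 19 6,8-bis(tert-butyldimethylsilyloxy)-5-chloro-3-(chloromethyl)-1H-isochromen-1-one
Product: 20 diethyl {[6,8-bis(tert-butyldimethylsilyloxy)-5-chloro-1-oxo-1H-isochromen-3-yl]methyl}phosphonate
Conditions: P(OEt)3, 120 °C
Reagents that add atoms: triethyl phosphite, CCOP(OCC)OCC
Why: Michaelis–Arbuzov reaction of the allylic-type chloride with the phosphite gives the phosphonate, as for halomethyl pyranones.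

Step 15
Reactants: 20 diethyl {[6,8-bis(tert-butyldimethylsilyloxy)-5-chloro-1-oxo-1H-isochromen-3-yl]methyl}phosphonate; 12 (2E)-3-[(2R,3R,5S)-3-(tert-butyldimethylsilyloxy)-5-methyloxolan-2-yl]prop-2-enal
Product: 21 6,8-bis(tert-butyldimethylsilyloxy)-3-{(1E,3E)-4-[(2R,3R,5S)-3-(tert-butyldimethylsilyloxy)-5-methyloxolan-2-yl]buta-1,3-dien-1-yl}-5-chloro-1H-isochromen-1-one
Conditions: NaN(SiMe3)2, THF, −78 °C; then 12, −78 to 0 °C
Reagents that add atoms: none
Why: Horner–Wadsworth–Emmons olefination of the conjugation-stabilised phosphonate anion with the enal should form the C3′=C4′ bond with E geometry, as in couplings of pyranone methylphosphonates with polyenals.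

Step 16
Reactants: 21 6,8-bis(tert-butyldimethylsilyloxy)-3-{(1E,3E)-4-[(2R,3R,5S)-3-(tert-butyldimethylsilyloxy)-5-methyloxolan-2-yl]buta-1,3-dien-1-yl}-5-chloro-1H-isochromen-1-one
Product: 22 5-chloro-6,8-dihydroxy-3-{(1E,3E)-4-[(2R,3R,5S)-3-hydroxy-5-methyloxolan-2-yl]buta-1,3-dien-1-yl}-1H-isochromen-1-one
Conditions: HF·pyridine, pyridine, THF, 0 °C to rt
Reagents that add atoms: none
Why: Fluoride cleaves the two aryl silyl ethers and the alkyl silyl ether in one buffered, non-acidic desilylation that should spare the allylic oxolane ether, the diene and the lactone.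

Compound list

1 | tert-butyl (3S)-3-hydroxybutanoate | C[C@H](O)CC(=O)OC(C)(C)C | starting material
2 | ethynyl 4-methylphenyl sulfone | C#CS(=O)(=O)c1ccc(C)cc1 | starting material
3 | tert-butyl (3S)-3-{[(E)-2-(4-methylphenylsulfonyl)ethenyl]oxy}butanoate | C[C@H](O/C=C/S(=O)(=O)c1ccc(C)cc1)CC(=O)OC(C)(C)C | intermediate
4 | (3S)-3-{[(E)-2-(4-methylphenylsulfonyl)ethenyl]oxy}butanoic acid | C[C@H](O/C=C/S(=O)(=O)c1ccc(C)cc1)CC(=O)O | intermediate
5 | Se-phenyl (3S)-3-{[(E)-2-(4-methylphenylsulfonyl)ethenyl]oxy}butaneselenoate | C[C@H](O/C=C/S(=O)(=O)c1ccc(C)cc1)CC(=O)[Se]c1ccccc1 | intermediate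
6 | (2S,5S)-5-methyl-2-[(4-methylphenylsulfonyl)methyl]oxolan-3-one | C[C@H]1CC(=O)[C@@H](CS(=O)(=O)c2ccc(C)cc2)O1 | intermediate
7 | (2S,3R,5S)-5-methyl-2-[(4-methylphenylsulfonyl)methyl]oxolan-3-ol | C[C@H]1C[C@@H](O)[C@@H](CS(=O)(=O)c2ccc(C)cc2)O1 | intermediate
8 | tert-butyl(dimethyl){[(2S,3R,5S)-5-methyl-2-[(4-methylphenylsulfonyl)methyl]oxolan-3-yl]oxy}silane | C[C@H]1C[C@@H](O[Si](C)(C)C(C)(C)C)[C@@H](CS(=O)(=O)c2ccc(C)cc2)O1 | intermediate
9 | tert-butyl(dimethyl){[(2S,3R,5S)-5-methyl-2-[(4-methylphenylsulfonyl)(trimethylsilyloxy)methyl]oxolan-3-yl]oxy}silane, both epimers at the sulfonyl carbon | C[C@H]1C[C@@H](O[Si](C)(C)C(C)(C)C)[C@@H](C(O[Si](C)(C)C)S(=O)(=O)c2ccc(C)cc2)O1 | intermediate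
10 | (2S,3R,5S)-3-(tert-butyldimethylsilyloxy)-5-methyloxolane-2-carbaldehyde | C[C@H]1C[C@@H](O[Si](C)(C)C(C)(C)C)[C@@H](C=O)O1 | intermediate
11 | (triphenylphosphoranylidene)acetaldehyde | O=CC=P(c1ccccc1)(c1ccccc1)c1ccccc1 | starting material
12 | (2E)-3-[(2R,3R,5S)-3-(tert-butyldimethylsilyloxy)-5-methyloxolan-2-yl]prop-2-enal | C[C@H]1C[C@@H](O[Si](C)(C)C(C)(C)C)[C@@H](/C=C/C=O)O1 | intermediate
13 | methyl 2,4-dihydroxy-6-methylbenzoate | COC(=O)c1c(C)cc(O)cc1O | starting material
14 | methyl 3-chloro-4,6-dihydroxy-2-methylbenzoate | COC(=O)c1c(C)c(Cl)c(O)cc1O | intermediate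
15 | methyl 3-chloro-4,6-bis(methoxymethoxy)-2-methylbenzoate | COC(=O)c1c(C)c(Cl)c(OCOC)cc1OCOC | intermediate
16 | 2-chloro-N-methoxy-N-methylacetamide | CON(C)C(=O)CCl | starting material
17 | methyl 3-chloro-2-(3-chloro-2-oxopropyl)-4,6-bis(methoxymethoxy)benzoate | COC(=O)c1c(CC(=O)CCl)c(Cl)c(OCOC)cc1OCOC | intermediate
18 | 5-chloro-3-(chloromethyl)-6,8-dihydroxy-1H-isochromen-1-one | ClCc1cc2c(Cl)c(O)cc(O)c2c(=O)o1 | intermediate
19 | 6,8-bis(tert-butyldimethylsilyloxy)-5-chloro-3-(chloromethyl)-1H-isochromen-1-one | ClCc1cc2c(Cl)c(O[Si](C)(C)C(C)(C)C)cc(O[Si](C)(C)C(C)(C)C)c2c(=O)o1 | intermediate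
20 | diethyl {[6,8-bis(tert-butyldimethylsilyloxy)-5-chloro-1-oxo-1H-isochromen-3-yl]methyl}phosphonate | CCOP(=O)(OCC)Cc1cc2c(Cl)c(O[Si](C)(C)C(C)(C)C)cc(O[Si](C)(C)C(C)(C)C)c2c(=O)o1 | intermediate
21 | 6,8-bis(tert-butyldimethylsilyloxy)-3-{(1E,3E)-4-[(2R,3R,5S)-3-(tert-butyldimethylsilyloxy)-5-methyloxolan-2-yl]buta-1,3-dien-1-yl}-5-chloro-1H-isochromen-1-one | C[C@H]1C[C@@H](O[Si](C)(C)C(C)(C)C)[C@@H](/C=C/C=C/c2cc3c(Cl)c(O[Si](C)(C)C(C)(C)C)cc(O[Si](C)(C)C(C)(C)C)c3c(=O)o2)O1 | intermediate
22 | 5-chloro-6,8-dihydroxy-3-{(1E,3E)-4-[(2R,3R,5S)-3-hydroxy-5-methyloxolan-2-yl]buta-1,3-dien-1-yl}-1H-isochromen-1-one | C[C@H]1C[C@@H](O)[C@@H](/C=C/C=C/c2cc3c(Cl)c(O)cc(O)c3c(=O)o2)O1 | target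

Total step count: 16. Longest linear sequence: 10 steps (steps 1 to 8, then 15 and 16); the isocoumarin branch (steps 9 to 14) joins at step 15.

Steps most likely to fail

Step 7. The α-alkoxy aldehyde may epimerise at C2 or lose the silyloxy group by β-elimination while it is still in the basic silanolate medium, and oxygen transfer to the carbanion may stay incomplete. The fallback avoids the aldehyde altogether. It sets out from 8: the lithiated sulfone (n-BuLi, THF, −78 °C) is trapped with monomeric formaldehyde and then Ac2O to give 2-[(2S,3R,5S)-3-(tert-butyldimethylsilyloxy)-5-methyloxolan-2-yl]-2-(4-methylphenylsulfonyl)ethyl acetate F1. Reductive elimination with Na/Hg (Na2HPO4, MeOH–THF, −20 °C; Julia–Lythgoe methylenation) should give tert-butyl{[(2R,3R,5S)-2-ethenyl-5-methyloxolan-3-yl]oxy}dimethylsilane F2. Cross-metathesis of F2 with crotonaldehyde (second-generation Hoveyda–Grubbs catalyst RuCl2(H2IMes)(=CH-C6H4-2-OiPr), CH2Cl2, 40 °C) comes back to the route at enal 12, so that steps 7 and 8 are bypassed.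

Step 11. Proton transfer from the α-chloro amide to the benzylic anion, or displacement of chloride in place of acyl transfer, would return the toluate or give alkylated material. The fallback sets out from 15: the same lithiated toluate is acylated with 2-(tert-butyldimethylsilyloxy)-N-methoxy-N-methylacetamide, which has neither an activated α-hydrogen nor a leaving group, to give methyl 2-[3-(tert-butyldimethylsilyloxy)-2-oxopropyl]-3-chloro-4,6-bis(methoxymethoxy)benzoate F3. Aqueous CF3CO2H should then lactonise F3 and remove all three protecting groups to give 5-chloro-6,8-dihydroxy-3-(hydroxymethyl)-1H-isochromen-1-one F4. Chlorination of the primary allylic alcohol alone (PPh3, CCl4, MeCN; Appel reaction, phenols untouched) comes back to the route at 18.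

Step 4. Hydrogen transfer to the acyl radical before ring closure, loss of CO, or β-elimination of the sulfonylvinyl alkoxide from the activated selenoester during its preparation would lower the return, and the 2,5-cis preference could be eroded at higher temperature. The fallback closes the same C2–C3 bond through a ketyl radical anion instead. It sets out from acid 4: reduction with BH3·SMe2 gives (3S)-3-{[(E)-2-(4-methylphenylsulfonyl)ethenyl]oxy}butan-1-ol F5, and Dess–Martin oxidation gives (3S)-3-{[(E)-2-(4-methylphenylsulfonyl)ethenyl]oxy}butanal F6. Reductive aldehyde–alkene cyclisation with SmI2 (MeOH, THF, 0 °C), a reaction known for β-alkoxyacrylates, should again favour the 2,5-cis ring and give (2S,3S,5S)-5-methyl-2-[(4-methylphenylsulfonyl)methyl]oxolan-3-ol F7, whose C3 configuration is immaterial. Dess–Martin oxidation of F7 comes back to the route at ketone 6.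

Further compounds
F1 | step 7 | 2-[(2S,3R,5S)-3-(tert-butyldimethylsilyloxy)-5-methyloxolan-2-yl]-2-(4-methylphenylsulfonyl)ethyl acetate, both epimers at the sulfonyl carbon | C[C@H]1C[C@@H](O[Si](C)(C)C(C)(C)C)[C@@H](C(COC(C)=O)S(=O)(=O)c2ccc(C)cc2)O1
F2 | step 7 | tert-butyl{[(2R,3R,5S)-2-ethenyl-5-methyloxolan-3-yl]oxy}dimethylsilane | C[C@H]1C[C@@H](O[Si](C)(C)C(C)(C)C)[C@@H](C=C)O1
F3 | step 11 | methyl 2-[3-(tert-butyldimethylsilyloxy)-2-oxopropyl]-3-chloro-4,6-bis(methoxymethoxy)benzoate | COC(=O)c1c(CC(=O)CO[Si](C)(C)C(C)(C)C)c(Cl)c(OCOC)cc1OCOC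
F4 | step 11 | 5-chloro-6,8-dihydroxy-3-(hydroxymethyl)-1H-isochromen-1-one | OCc1cc2c(Cl)c(O)cc(O)c2c(=O)o1
F5 | step 4 | (3S)-3-{[(E)-2-(4-methylphenylsulfonyl)ethenyl]oxy}butan-1-ol | C[C@H](O/C=C/S(=O)(=O)c1ccc(C)cc1)CCO
F6 | step 4 | (3S)-3-{[(E)-2-(4-methylphenylsulfonyl)ethenyl]oxy}butanal | C[C@H](O/C=C/S(=O)(=O)c1ccc(C)cc1)CC=O
F7 | step 4 | (2S,3S,5S)-5-methyl-2-[(4-methylphenylsulfonyl)methyl]oxolan-3-ol | C[C@H]1C[C@H](O)[C@@H](CS(=O)(=O)c2ccc(C)cc2)O1
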